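## Structural features

The target is a biflavanoid of the 5-deoxy series in which two chroman units, each a benzene ring A fused to a dihydropyran ring C with a 4-hydroxyphenyl ring B on C2 and hydroxyls on C7 and C8, are joined by one single bond from C4 of the upper unit to C6' of ring A of the lower unit. The upper unit is a 2,3-cis-flavan-3-ol whose C4 aryl group is trans to the 3-hydroxyl (2R,3R,4S), and the lower unit is a 2',3'-trans-3',4'-trans-flavan-3',4'-diol (2'R,3'S,4'R). The six stereocentres therefore form two contiguous triads, C2–C3–C4 and C2'–C3'–C4', separated by the aryl carbon C6', so neither triad can control the other. Fragile points are the benzylic 4'-hydroxyl, which lies para to the 7'-oxygen and ionises in acid with epimerisation or condensation, the acid-labile interflavanyl C4–C6' bond, both benzylic C2–O1 ether bonds, and the two pyrogallol-type rings A, which oxidise in air once the phenols are free. The real difficulty is twofold: C6' must be alkylated by upper C4 although lower ring A is no better a nucleophile than upper ring A, and the all-trans lower triad must be raised without letting water add to a free C4' cation, because small oxygen nucleophiles add to 2,3-trans-flavan-4-yl cations mainly cis to the 3-oxygen. The key step uses the fact that O1' and C4' of lower ring C sit on the adjacent ring A carbons C8a' and C4a', so that with C3'=C4' as a double bond ring C is a 2H-chromene that closes by metathesis between a vinyl group on C4a' and an allyl ether on the C8a' oxygen, leaving C2' as the only centre a reagent must set.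

## Logic of the disconnections

23 from 22. The seven O–benzyl bonds are cut. Benzyl is the only protecting group, so one neutral hydrogenolysis ends the synthesis and the free, air- and acid-sensitive polyphenol appears only in the last flask. The demand is that the benzylic C4'–OH and C2–O1 bonds survive.

22 from 21. The C4'–H bond is cut back to a C4' carbonyl. This erases C4' and lets it be reset by axial hydride delivery on a 2,3-trans-dihydroflavonol, which gives the 3',4'-trans alcohol. Opening an epoxide with water would pass through the C4' cation and lean to the cis diol, so the ketone is the safer source of this centre.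

21 from 19 through 20. The C3'–O and C4'–O bonds are cut back to the C3'=C4' alkene. The C3' oxygen arrives by epoxidation on the face opposite the 2'-aryl group. The C4' oxygen arrives as a ketone, so its momentary configuration is irrelevant. The demand is chemoselective oxidation of one alkene among electron-rich arenes.

19 from 18. The C3'=C4' bond is cut by ring-closing metathesis, which removes lower ring C and leaves two terminal alkenes ortho to each other. The substitution pattern of 18 needs no change: C8', C4a' and C6' are all blocked, both alkenes are monosubstituted, and every protecting group is benzyl. The demand is that neither alkene migrates and that the allylic, benzylic C2'–H stays untouched.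

18 from 17 and 6. The C2'–O bond is cut. An asymmetric allylic etherification builds the only reagent-set centre of the lower unit in one catalytic step, independent of the distant upper centres. The demand is branched selectivity and face control on an aryloxide that is substituted at both ortho positions.

17 from 16. The vinyl C=C is cut to an aldehyde. The formyl group is a robust placeholder that survives Lewis acid, whereas a styrene would not.

16 from 15 and 2. The interflavanyl C4–C6' bond is cut. An upper C4 cation meets C5 of 2, the one ring position activated by a para hydroxyl and an ortho benzyloxy group, so the regiochemistry is unambiguous, and attack anti to the axial 3-benzyloxy group sets C4. The demands are a non-chelating promoter (TiCl4 would bind the hydroxyl–formyl pair and switch the nucleophile off), excess 2 and slow addition of 15, because upper ring A is a competing nucleophile.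

15 back to 11. The C4–O bond is cut (benzylic oxidation of 14), then the 3-O–benzyl bond (13), then the configuration at C3 is traced back through 12 to the 2,3-trans alcohol 11. Every addition to a 2-aryl chromene goes anti to the aryl group, so the cis relation has to come from reduction of the ketone.

11 back to 7 and 6. The C3–O bond is cut to the alkene of 9 (hydroboration through 10), ring C of 9 is cut by metathesis to 8, and the C2–O bond of 8 is cut to 7 and 6. The upper unit is thus made by the same etherification–metathesis pair as the lower one, from the same two building blocks, and steps 6 and 7 rehearse steps 15 and 16.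

7, 2 and 6 to starting materials. 7 comes from 2 by olefination and 2 from 1 by double O-benzylation. 6 comes from 3 through 4 and 5 by olefination, reduction and acylation. Both rings A derive from 1 and both rings B from 3.

## Other disconnections considered

Alternative 1: The cut is the C4–C4a bond of upper ring C. In the forward step Me3SiOTf ionises the C4 benzoate of the open-chain substrate A1 (both C4 epimers converge), the C3 benzoate bridges the cation as a dioxolanylium ion, and the 2,3-bis(benzyloxy)phenoxy ring attacks C4 through its free ortho carbon anti to the bridge, giving A2 with the 3,4-trans relation.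
- In its favour: the closure is intramolecular, so the interflavanyl bond is in place beforehand, made by a polar addition at a position of lower ring A fixed by a halogen or metal. No two rings A compete, and on this point the alternative is better than the chosen plan, whose step 13 relies on excess nucleophile. The 4'-ketone of A2 would be reduced to the trans diol exactly as in step 18, so the two plans are equal there.
- Against it: A1 carries three contiguous stereocentres that must be built in an open chain. One is a benzylic aryl ether at C2 that the same Lewis acid can ionise, which threatens C2. The lower dihydroflavonol must survive organometallic and Lewis acid steps although it opens easily by retro-oxa-Michael reaction. The benzoate adds a deprotection on base-sensitive material.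
- Comparison: on structure it solves the regiochemistry on ring A better. On mechanism both plans set C4 through a cation next to the 3-oxygen (anchimeric control there, anti attack on a ring here), with comparable reliability. On step economy the chosen plan should be shorter, because both heterocycles come from two building blocks by the same two reactions.

Alternative 2: The cut is the O1–C2 bond of upper ring C. In the forward step PPh3 and diisopropyl azodicarboxylate activate the benzylic C2 hydroxyl of the anti-configured substrate A3 and the C8a phenol displaces it with inversion, giving A4.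
- In its favour: the conditions are neutral. The 2,3-cis relation arises directly, with no oxidation–reduction correction at C3; here the alternative is better than the chosen plan, which spends steps 9 and 10 on that. The lower triad is complete before the closure, so A4 already has the oxidation level of the target, which is again better.
- Against it: C2 is a para-benzyloxybenzylic carbon, so the oxyphosphonium ion can ionise and close through the cation, which favours the 2,3-trans isomer and would erode the very centre the step is meant to set. The phenol is flanked on both sides. A3 needs a diarylmethine and two carbinol centres in an open chain plus a complete, separately protected flavan-3,4-diol, for which no short access is evident. Two silyl ethers must be removed beside the benzyl groups.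
- Comparison: on structure the alternative is closer to the target late in the route. On mechanism a stereospecific displacement at this benzylic centre is less secure than substrate-controlled additions to a ring. On step economy it should be longer.

Alternative 3: The cut is the pair C5'–C6' and C4a'–C8a', so lower ring A is made and not substituted. In the forward step the diene A5, carried on upper C4, adds to 3-butyn-2-one A6; loss of methanol and of the silyl groups gives the ortho-hydroxyaryl methyl ketone A7.
- In its favour: the position of the upper unit on ring A follows from the polarity of the cycloaddition and not from a competition between arenes; on the regiochemistry of the interflavanyl link this is better than the chosen plan. A7 opens the chalcone–dihydroflavonol route, whose last reduction equals step 18.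
- Against it: A5 must be made by adding a four-carbon nucleophile to the upper C4 cation and silylating twice, and it is hydrolytically labile. The thermal step must spare a 4-substituted flavan. A7 still needs differentiation of two phenols, an aldol condensation and an enantioselective epoxidation–cyclisation to set C2' and C3' on a crowded chalcone, whereas the chosen plan sets C2' in one catalytic step and derives C3' and C4' from it.
- Comparison: on structure the regiochemistry is better and the stereocontrol of the lower unit weaker. On mechanism the pericyclic ring construction is clean but front-loads sensitive enol ethers, while metathesis is neutral and late. On step economy ring C remains to be built after the key step, so the route should be longer.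

Key step: step 16

Assumption: the catalyst from [Ir(cod)Cl]2 and the (Sa,Sc,Sc) phosphoramidite is taken to give the (S)-1-arylallyl aryl ether, the usual sense for this ligand family; if the sense proved opposite, the (Ra,Rc,Rc) ligand would be used with no other change.

Abbreviations and descriptors:
- L = (Sa,Sc,Sc)-O,O'-(1,1'-binaphthalene-2,2'-diyl)-N,N-bis(1-phenylethyl)phosphoramidite.
- Fl = the upper group (2R,3R,4R)-3,7,8-tris(benzyloxy)-2-[4-(benzyloxy)phenyl]-3,4-dihydro-2H-chromen-4-yl.
- Upper C4 is R in the benzyl ethers 16–22 and S in 23 with no change of geometry, only of CIP priorities.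
- For the same reason C2' is S in 18–19 and R in 20–23.

## Route

Step 1
Reactants: 1 2,3,4-trihydroxybenzaldehyde
Product: 2 3,4-bis(benzyloxy)-2-hydroxybenzaldehyde
Conditions: BnBr (2.05 equiv), K2CO3 (2.2 equiv), DMF, 0 to 20 °C
Reagents that add atoms: benzyl bromide, BrCc1ccccc1
Why: Williamson etherification; the 4-OH (para to the formyl group) and then the 3-OH react, while the 2-OH is tied in a hydrogen bond to the carbonyl and its phenoxide is the least nucleophilic, so two equivalents should stop at the 3,4-diether.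

Step 2
Reactants: 3 4-(benzyloxy)benzaldehyde
Product: 4 ethyl (E)-3-[4-(benzyloxy)phenyl]prop-2-enoate
Conditions: (EtO)2P(O)CH2CO2Et, NaH, THF, 0 to 20 °C
Reagents that add atoms: triethyl phosphonoacetate, CCOC(=O)CP(=O)(OCC)OCC
Why: Horner–Wadsworth–Emmons olefination of a non-enolisable aryl aldehyde with a stabilised phosphonate anion should give the E-cinnamate.

Step 3
Reactants: 4 ethyl (E)-3-[4-(benzyloxy)phenyl]prop-2-enoate
Product: 5 (E)-3-[4-(benzyloxy)phenyl]prop-2-en-1-ol
Conditions: i-Bu2AlH (2.3 equiv), CH2Cl2, −78 to 0 °C; aq. potassium sodium tartrate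
Reagents that add atoms: none
Why: 1,2-Reduction of the conjugated ester by i-Bu2AlH gives the allylic alcohol without touching the alkene or the benzyl ether.

Step 4
Reactants: 5 (E)-3-[4-(benzyloxy)phenyl]prop-2-en-1-ol
Product: 6 (E)-3-[4-(benzyloxy)phenyl]prop-2-en-1-yl methyl carbonate
Conditions: ClCO2Me, pyridine, CH2Cl2, 0 °C
Reagents that add atoms: methyl chloroformate, COC(=O)Cl
Why: Acylation of the primary allylic alcohol under base, so that the electron-rich cinnamyl system does not ionise; the carbonate is the leaving group for the catalyst made from [Ir(cod)Cl]2 and L.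

Step 5
Reactants: 2 3,4-bis(benzyloxy)-2-hydroxybenzaldehyde
Product: 7 2,3-bis(benzyloxy)-6-ethenylphenol
Conditions: Ph3PCH3Br (2.5 equiv), KOt-Bu (2.4 equiv), THF, 0 to 20 °C
Reagents that add atoms: methyltriphenylphosphonium bromide, C[P+](c1ccccc1)(c1ccccc1)c1ccccc1.[Br-]
Why: Wittig methylenation; the first equivalent of ylide only deprotonates the phenol and the excess olefinates the aldehyde; the vinylphenol is used at once because it polymerises on standing.

Step 6
Reactants: 7 2,3-bis(benzyloxy)-6-ethenylphenol; 6 (E)-3-[4-(benzyloxy)phenyl]prop-2-en-1-yl methyl carbonate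
Product: 8 1,2-bis(benzyloxy)-3-{[(1S)-1-[4-(benzyloxy)phenyl]prop-2-en-1-yl]oxy}-4-ethenylbenzene
Conditions: LiN(SiMe3)2 (1.0 equiv), THF, 0 °C; 6 (1.3 equiv), [Ir(cod)Cl]2 (2 mol %), L (4 mol %), catalyst preactivated with n-PrNH2, THF, 50 °C
Reagents that add atoms: none
Why: Iridium-catalysed asymmetric allylic etherification: the cyclometalated complex from [Ir(cod)Cl]2 and L ionises the carbonate to an allyliridium species that the aryloxide attacks at the aryl-bearing terminus, and the ligand fixes the face, which sets upper C2; the lithium methoxide set free is too poor a nucleophile to compete.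

Step 7
Reactants: 8 1,2-bis(benzyloxy)-3-{[(1S)-1-[4-(benzyloxy)phenyl]prop-2-en-1-yl]oxy}-4-ethenylbenzene
Product: 9 (2S)-7,8-bis(benzyloxy)-2-[4-(benzyloxy)phenyl]-2H-chromene
Conditions: second-generation Grubbs catalyst (H2IMes)(PCy3)Cl2Ru=CHPh (3 mol %), 1,4-benzoquinone (10 mol %), CH2Cl2 (10 mM), 40 °C
Reagents that add atoms: none
Why: Ring-closing metathesis of a 2-vinylaryl allyl ether to a 2H-chromene, the closure of the key step on the monomer; the stereocentre is not involved and benzoquinone suppresses hydride-mediated alkene migration.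

Step 8
Reactants: 9 (2S)-7,8-bis(benzyloxy)-2-[4-(benzyloxy)phenyl]-2H-chromene
Product: 11 (2R,3S)-7,8-bis(benzyloxy)-2-[4-(benzyloxy)phenyl]-3,4-dihydro-2H-chromen-3-ol, via alkylborane 10 (not isolated)
Conditions: BH3·THF (1.2 equiv), THF, 0 to 20 °C; then aq. NaOH, 30% H2O2, 0 °C
Reagents that add atoms: hydrogen peroxide, OO
Why: Hydroboration–oxidation: boron adds to C3, the β-carbon of the alkoxy-substituted styrene, from the face opposite the 2-aryl group, and oxidation with retention should give the 2,3-trans alcohol.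

Step 9
Reactants: 11 (2R,3S)-7,8-bis(benzyloxy)-2-[4-(benzyloxy)phenyl]-3,4-dihydro-2H-chromen-3-ol
Product: 12 (2R)-7,8-bis(benzyloxy)-2-[4-(benzyloxy)phenyl]-2H-chromen-3(4H)-one
Conditions: Dess–Martin periodinane (1.5 equiv), pyridine, CH2Cl2, 20 °C
Reagents that add atoms: none
Why: Dess–Martin oxidation under buffered, non-basic conditions should give the flavan-3-one without enolisation toward C2, so the C2 centre is kept.

Step 10
Reactants: 12 (2R)-7,8-bis(benzyloxy)-2-[4-(benzyloxy)phenyl]-2H-chromen-3(4H)-one
Product: 13 (2R,3R)-7,8-bis(benzyloxy)-2-[4-(benzyloxy)phenyl]-3,4-dihydro-2H-chromen-3-ol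
Conditions: LiBH(s-Bu)3 (1.5 equiv), LiBr, THF, −78 °C
Reagents that add atoms: none
Why: The bulky hydride attacks the ketone equatorially, from the face opposite the 2-aryl group, and should give the axial 2,3-cis alcohol; this sets upper C3.

Step 11
Reactants: 13 (2R,3R)-7,8-bis(benzyloxy)-2-[4-(benzyloxy)phenyl]-3,4-dihydro-2H-chromen-3-ol
Product: 14 (2R,3R)-3,7,8-tris(benzyloxy)-2-[4-(benzyloxy)phenyl]-3,4-dihydro-2H-chromene
Conditions: NaH (1.5 equiv), BnBr (1.3 equiv), DMF, 0 to 20 °C
Reagents that add atoms: benzyl bromide, BrCc1ccccc1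
Why: Williamson etherification of the secondary alkoxide; the 3-O-benzyl group keeps the alcohol out of the cation chemistry and falls in the final hydrogenolysis.

Step 12
Reactants: 14 (2R,3R)-3,7,8-tris(benzyloxy)-2-[4-(benzyloxy)phenyl]-3,4-dihydro-2H-chromene
Product: 15 (2R,3R,4S)-3,7,8-tris(benzyloxy)-2-[4-(benzyloxy)phenyl]-4-(2-ethoxyethoxy)-3,4-dihydro-2H-chromene
Conditions: DDQ (2 equiv), 2-ethoxyethanol (5 equiv), CH2Cl2, 20 °C
Reagents that add atoms: 2-ethoxyethanol, CCOCCO
Why: Benzylic oxidation by hydride abstraction with DDQ: the charge-transfer complex forms on the electron-rich ring A, the C4 cation is stabilised by O1 (ortho) and the 7-oxygen (para), and the alcohol traps it trans to the 3-benzyloxy group; the C4 configuration is of no consequence because the group is ionised again in step 13.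

Step 13
Reactants: 15 (2R,3R,4S)-3,7,8-tris(benzyloxy)-2-[4-(benzyloxy)phenyl]-4-(2-ethoxyethoxy)-3,4-dihydro-2H-chromene; 2 3,4-bis(benzyloxy)-2-hydroxybenzaldehyde
Product: 16 3,4-bis(benzyloxy)-5-Fl-2-hydroxybenzaldehyde
Conditions: 2 (4 equiv), Me3SiOTf (0.3 equiv), CH2Cl2, −40 to −10 °C, slow addition of 15; Et3N quench
Reagents that add atoms: none
Why: Friedel–Crafts alkylation: the silyl triflate ionises the 4-alkoxy group and the flavan-4-yl cation is attacked by C5 of 2, the only position with a para hydroxyl and an ortho benzyloxy group, from the face opposite the axial 3-benzyloxy group, which sets upper C4 as 3,4-trans; excess 2 and slow addition are needed because ring A of 15 and of 16 are competing nucleophiles, and O-alkylation of the phenol is reversible under the acid.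

Step 14
Reactants: 16 3,4-bis(benzyloxy)-5-Fl-2-hydroxybenzaldehyde
Product: 17 2,3-bis(benzyloxy)-6-ethenyl-4-Fl-phenol
Conditions: Ph3PCH3Br (3 equiv), KOt-Bu (2.9 equiv), THF, 0 to 20 °C
Reagents that add atoms: methyltriphenylphosphonium bromide, C[P+](c1ccccc1)(c1ccccc1)c1ccccc1.[Br-]
Why: Wittig methylenation of the salicylaldehyde as in step 5; the ylide is not basic enough to remove the doubly benzylic C4–H.

Step 15
Reactants: 17 2,3-bis(benzyloxy)-6-ethenyl-4-Fl-phenol; 6 (E)-3-[4-(benzyloxy)phenyl]prop-2-en-1-yl methyl carbonate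
Product: 18 (2R,3R,4R)-3,7,8-tris(benzyloxy)-2-[4-(benzyloxy)phenyl]-4-[2,3-bis(benzyloxy)-4-{[(1S)-1-[4-(benzyloxy)phenyl]prop-2-en-1-yl]oxy}-5-ethenylphenyl]-3,4-dihydro-2H-chromene
Conditions: LiN(SiMe3)2 (1.0 equiv), THF, 0 °C; 6 (1.5 equiv), [Ir(cod)Cl]2 (4 mol %), L (8 mol %), catalyst preactivated with n-PrNH2, THF, 40 °C
Reagents that add atoms: none
Why: Iridium-catalysed asymmetric allylic etherification as in step 6, now with the aryloxide as the limiting partner; C2' is set by the ligand, independent of the remote upper centres, and with both ortho positions and the para position of the aryloxide blocked only O-allylation is possible.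

Step 16
Reactants: 18 (2R,3R,4R)-3,7,8-tris(benzyloxy)-2-[4-(benzyloxy)phenyl]-4-[2,3-bis(benzyloxy)-4-{[(1S)-1-[4-(benzyloxy)phenyl]prop-2-en-1-yl]oxy}-5-ethenylphenyl]-3,4-dihydro-2H-chromene
Product: 19 (2R,3R,4R)-3,7,8-tris(benzyloxy)-2-[4-(benzyloxy)phenyl]-4-{(2S)-7,8-bis(benzyloxy)-2-[4-(benzyloxy)phenyl]-2H-chromen-6-yl}-3,4-dihydro-2H-chromene
Conditions: second-generation Grubbs catalyst (H2IMes)(PCy3)Cl2Ru=CHPh (5 mol %), 1,4-benzoquinone (10 mol %), CH2Cl2 (5 mM), 40 °C; filtration through Et3N-deactivated silica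
Reagents that add atoms: none
Why: Ring-closing olefin metathesis: the benzylidene (H2IMes)(PCy3)Cl2Ru=CHPh exchanges with one terminal alkene of 18, the new alkylidene adds to the second alkene in a [2+2] cycloaddition, and cycloreversion of the ruthenacyclobutane releases the C3'=C4' bond with ethylene as the only by-product. The closest known reaction type is the closure of 2-vinylaryl allyl ethers to 2H-chromenes, which step 7 rehearses. Lower ring C closes as a six-membered ring between two monosubstituted alkenes held ortho to each other on ring A, so closure should win over intermolecular metathesis at this dilution and the new alkene is necessarily cis within the ring. No stereocentre is formed, and C2' keeps the configuration set in step 15 because none of its bonds takes part. The selectivity needed is chemical: no migration of either alkene and no abstraction of the allylic, benzylic C2'–H, which benzoquinone secures by intercepting ruthenium hydride species. A Claisen rearrangement cannot compete because C8', C4a' and C6' all carry substituents, and the benzyl ethers and the diarylmethine C4–H are inert to the carbene. The product is an acid-labile allylic, benzylic ether, so it is kept away from acidic surfaces and used at once.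

Step 17
Reactants: 19 (2R,3R,4R)-3,7,8-tris(benzyloxy)-2-[4-(benzyloxy)phenyl]-4-{(2S)-7,8-bis(benzyloxy)-2-[4-(benzyloxy)phenyl]-2H-chromen-6-yl}-3,4-dihydro-2H-chromene
Product: 21 (2R,3R)-7,8-bis(benzyloxy)-2-[4-(benzyloxy)phenyl]-6-Fl-3-hydroxy-2,3-dihydro-4H-chromen-4-one, via epoxide 20 (not isolated)
Conditions: dimethyldioxirane (1.2 equiv), acetone/CH2Cl2, −40 to −10 °C; evaporate cold; DMSO/CH2Cl2, camphorsulfonic acid (5 mol %), 0 to 20 °C; then i-Pr2NEt
Reagents that add atoms: dimethyldioxirane, CC1(C)OO1; dimethyl sulfoxide, CS(C)=O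
Why: Epoxidation on the face opposite the 2'-aryl group sets the C3' oxygen trans to it; the electron-rich benzylic epoxide is then opened at C4' by dimethyl sulfoxide and the alkoxysulfonium salt collapses with base to the ketone (Kornblum-type oxidation of an epoxide to an α-hydroxy ketone), so water never meets the C4' cation and the momentary C4' configuration does not matter.

Step 18
Reactants: 21 (2R,3R)-7,8-bis(benzyloxy)-2-[4-(benzyloxy)phenyl]-6-Fl-3-hydroxy-2,3-dihydro-4H-chromen-4-one
Product: 22 (2R,3S,4R)-7,8-bis(benzyloxy)-2-[4-(benzyloxy)phenyl]-6-Fl-3,4-dihydro-2H-chromene-3,4-diol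
Conditions: NaBH4 (2 equiv), THF/MeOH, −20 to 0 °C
Reagents that add atoms: none
Why: Borohydride reduction of a 2,3-trans-dihydroflavonol: hydride enters axially at C4' of the half-chair in which the 2'-aryl and 3'-hydroxyl groups are equatorial and should give the equatorial 4'-hydroxyl trans to the 3'-hydroxyl; this sets C4'.

Step 19
Reactants: 22 (2R,3S,4R)-7,8-bis(benzyloxy)-2-[4-(benzyloxy)phenyl]-6-Fl-3,4-dihydro-2H-chromene-3,4-diol
Product: 23 (2R,3S,4R)-2-(4-hydroxyphenyl)-6-[(2R,3R,4S)-3,7,8-trihydroxy-2-(4-hydroxyphenyl)-3,4-dihydro-2H-chromen-4-yl]-3,4-dihydro-2H-chromene-3,4,7,8-tetrol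
Conditions: H2 (1 atm), Pd(OH)2/C, THF/MeOH, 20 °C; filtration under argon, freeze-drying
Reagents that add atoms: none
Why: Hydrogenolysis of the seven O-benzyl groups under neutral conditions; no acid is added so the 4'-hydroxyl does not ionise, and the reaction is stopped at full debenzylation to spare the benzylic C4'–O and C2–O1 bonds.

## Compound list

1 | 2,3,4-trihydroxybenzaldehyde | O=Cc1ccc(O)c(O)c1O | starting material
2 | 3,4-bis(benzyloxy)-2-hydroxybenzaldehyde | O=Cc1ccc(OCc2ccccc2)c(OCc2ccccc2)c1O | intermediate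
3 | 4-(benzyloxy)benzaldehyde | O=Cc1ccc(OCc2ccccc2)cc1 | starting material
4 | ethyl (E)-3-[4-(benzyloxy)phenyl]prop-2-enoate | CCOC(=O)/C=C/c1ccc(OCc2ccccc2)cc1 | intermediate
5 | (E)-3-[4-(benzyloxy)phenyl]prop-2-en-1-ol | OC/C=C/c1ccc(OCc2ccccc2)cc1 | intermediate
6 | (E)-3-[4-(benzyloxy)phenyl]prop-2-en-1-yl methyl carbonate | COC(=O)OC/C=C/c1ccc(OCc2ccccc2)cc1 | intermediate
7 | 2,3-bis(benzyloxy)-6-ethenylphenol | C=Cc1ccc(OCc2ccccc2)c(OCc2ccccc2)c1O | intermediate
8 | 1,2-bis(benzyloxy)-3-{[(1S)-1-[4-(benzyloxy)phenyl]prop-2-en-1-yl]oxy}-4-ethenylbenzene | C=Cc1ccc(OCc2ccccc2)c(OCc2ccccc2)c1O[C@@H](C=C)c1ccc(OCc2ccccc2)cc1 | intermediate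
9 | (2S)-7,8-bis(benzyloxy)-2-[4-(benzyloxy)phenyl]-2H-chromene | c1ccccc1COc1ccc(cc1)[C@H]1Oc2c(C=C1)ccc(OCc3ccccc3)c2OCc1ccccc1 | intermediate
10 | [(2S,3S)-7,8-bis(benzyloxy)-2-[4-(benzyloxy)phenyl]-3,4-dihydro-2H-chromen-3-yl]borane (boron trans to the 2-aryl group) | c1ccccc1COc1ccc(cc1)[C@H]1Oc2c(ccc(OCc3ccccc3)c2OCc2ccccc2)C[C@@H]1B | intermediate (not isolated)
11 | (2R,3S)-7,8-bis(benzyloxy)-2-[4-(benzyloxy)phenyl]-3,4-dihydro-2H-chromen-3-ol (2,3-trans) | c1ccccc1COc1ccc(cc1)[C@H]1Oc2c(ccc(OCc3ccccc3)c2OCc2ccccc2)C[C@@H]1O | intermediate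
12 | (2R)-7,8-bis(benzyloxy)-2-[4-(benzyloxy)phenyl]-2H-chromen-3(4H)-one | c1ccccc1COc1ccc(cc1)[C@H]1Oc2c(ccc(OCc3ccccc3)c2OCc2ccccc2)CC1=O | intermediate
13 | (2R,3R)-7,8-bis(benzyloxy)-2-[4-(benzyloxy)phenyl]-3,4-dihydro-2H-chromen-3-ol (2,3-cis) | c1ccccc1COc1ccc(cc1)[C@H]1Oc2c(ccc(OCc3ccccc3)c2OCc2ccccc2)C[C@H]1O | intermediate
14 | (2R,3R)-3,7,8-tris(benzyloxy)-2-[4-(benzyloxy)phenyl]-3,4-dihydro-2H-chromene | c1ccccc1COc1ccc(cc1)[C@H]1Oc2c(ccc(OCc3ccccc3)c2OCc2ccccc2)C[C@H]1OCc1ccccc1 | intermediate
15 | (2R,3R,4S)-3,7,8-tris(benzyloxy)-2-[4-(benzyloxy)phenyl]-4-(2-ethoxyethoxy)-3,4-dihydro-2H-chromene | c1ccccc1COc1ccc(cc1)[C@H]1Oc2c(ccc(OCc3ccccc3)c2OCc2ccccc2)[C@H](OCCOCC)[C@H]1OCc1ccccc1 | intermediate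
16 | 3,4-bis(benzyloxy)-2-hydroxy-5-{(2R,3R,4R)-3,7,8-tris(benzyloxy)-2-[4-(benzyloxy)phenyl]-3,4-dihydro-2H-chromen-4-yl}benzaldehyde | c1ccccc1COc1ccc(cc1)[C@H]1Oc2c(ccc(OCc3ccccc3)c2OCc2ccccc2)[C@H](c2cc(C=O)c(O)c(OCc3ccccc3)c2OCc2ccccc2)[C@H]1OCc1ccccc1 | intermediate
17 | 2,3-bis(benzyloxy)-6-ethenyl-4-{(2R,3R,4R)-3,7,8-tris(benzyloxy)-2-[4-(benzyloxy)phenyl]-3,4-dihydro-2H-chromen-4-yl}phenol | c1ccccc1COc1ccc(cc1)[C@H]1Oc2c(ccc(OCc3ccccc3)c2OCc2ccccc2)[C@H](c2cc(C=C)c(O)c(OCc3ccccc3)c2OCc2ccccc2)[C@H]1OCc1ccccc1 | intermediate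
18 | (2R,3R,4R)-3,7,8-tris(benzyloxy)-2-[4-(benzyloxy)phenyl]-4-[2,3-bis(benzyloxy)-4-{[(1S)-1-[4-(benzyloxy)phenyl]prop-2-en-1-yl]oxy}-5-ethenylphenyl]-3,4-dihydro-2H-chromene | c1ccccc1COc1ccc(cc1)[C@H]1Oc2c(ccc(OCc3ccccc3)c2OCc2ccccc2)[C@H](c2cc(C=C)c(O[C@@H](C=C)c3ccc(OCc4ccccc4)cc3)c(OCc3ccccc3)c2OCc2ccccc2)[C@H]1OCc1ccccc1 | intermediate
19 | (2R,3R,4R)-3,7,8-tris(benzyloxy)-2-[4-(benzyloxy)phenyl]-4-{(2S)-7,8-bis(benzyloxy)-2-[4-(benzyloxy)phenyl]-2H-chromen-6-yl}-3,4-dihydro-2H-chromene | c1ccccc1COc1ccc(cc1)[C@H]1Oc2c(ccc(OCc3ccccc3)c2OCc2ccccc2)[C@H](c2cc3c(c(OCc4ccccc4)c2OCc2ccccc2)O[C@H](c2ccc(OCc4ccccc4)cc2)C=C3)[C@H]1OCc1ccccc1 | intermediate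
20 | 3',4'-epoxide of 19 on the face opposite the 2'-aryl group (lower unit 2R,3S,4S) | c1ccccc1COc1ccc(cc1)[C@H]1Oc2c(ccc(OCc3ccccc3)c2OCc2ccccc2)[C@H](c2cc3c(c(OCc4ccccc4)c2OCc2ccccc2)O[C@H](c2ccc(OCc4ccccc4)cc2)[C@H]2O[C@H]23)[C@H]1OCc1ccccc1 | intermediate (not isolated)
21 | (2R,3R)-7,8-bis(benzyloxy)-2-[4-(benzyloxy)phenyl]-3-hydroxy-6-{(2R,3R,4R)-3,7,8-tris(benzyloxy)-2-[4-(benzyloxy)phenyl]-3,4-dihydro-2H-chromen-4-yl}-2,3-dihydro-4H-chromen-4-one | c1ccccc1COc1ccc(cc1)[C@H]1Oc2c(ccc(OCc3ccccc3)c2OCc2ccccc2)[C@H](c2cc3c(c(OCc4ccccc4)c2OCc2ccccc2)O[C@H](c2ccc(OCc4ccccc4)cc2)[C@@H](O)C3=O)[C@H]1OCc1ccccc1 | intermediate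
22 | (2R,3S,4R)-7,8-bis(benzyloxy)-2-[4-(benzyloxy)phenyl]-6-{(2R,3R,4R)-3,7,8-tris(benzyloxy)-2-[4-(benzyloxy)phenyl]-3,4-dihydro-2H-chromen-4-yl}-3,4-dihydro-2H-chromene-3,4-diol | c1ccccc1COc1ccc(cc1)[C@H]1Oc2c(ccc(OCc3ccccc3)c2OCc2ccccc2)[C@H](c2cc3c(c(OCc4ccccc4)c2OCc2ccccc2)O[C@H](c2ccc(OCc4ccccc4)cc2)[C@@H](O)[C@@H]3O)[C@H]1OCc1ccccc1 | intermediate
23 | (2R,3S,4R)-2-(4-hydroxyphenyl)-6-[(2R,3R,4S)-3,7,8-trihydroxy-2-(4-hydroxyphenyl)-3,4-dihydro-2H-chromen-4-yl]-3,4-dihydro-2H-chromene-3,4,7,8-tetrol | Oc1ccc([C@H]2Oc3c(ccc(O)c3O)[C@H](c3cc4c(c(O)c3O)O[C@H](c3ccc(O)cc3)[C@@H](O)[C@@H]4O)[C@H]2O)cc1 | target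

## Step count and least certain steps

Total step count: 19. Longest linear sequence: 17 steps (steps 2, 3 and 4, then steps 6 to 19, from 3 to 23). The chain from 1 (step 1, step 5, then steps 6 to 19) has 16 steps, and 6 enters the route twice, at steps 6 and 15.

Step 16 (key step). Most likely to go wrong: migration of an alkene by ruthenium hydride species (the allyl ether to an enol ether, or the product to the 4H-chromene), intermolecular metathesis between styrene termini, and ionisation of the allylic, benzylic C2'–O1' bond of the product on acidic surfaces. Fallback, setting out from 16 and coming back at 19: ring C is built on the salicylaldehyde. 1-(Benzyloxy)-4-ethynylbenzene is hydroborated with catecholborane (neat, 70 °C) to 2-[(E)-2-[4-(benzyloxy)phenyl]ethenyl]-1,3,2-benzodioxaborole F1, which water hydrolyses to (E)-2-[4-(benzyloxy)phenyl]ethenylboronic acid F2. Heating 16 with F2 and dibenzylamine in dioxane at 90 °C should give 19 together with the C2' epimer of 19 F3, by Petasis-type borono-Mannich addition, loss of the amine to an ortho-quinone methide and 6π-electrocyclisation. The two diastereomers would be separated on deactivated silica. The price is the loss of reagent control at C2'.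

Step 13. Most likely to go wrong: self-condensation, because C6 of ring A of 15 and of 16 competes with the formyl-deactivated nucleophile 2, and sluggish capture of the cation. Fallback, setting out from 15 and coming back at 16: the formyl group is introduced after the coupling. Commercial 2,3-bis(benzyloxy)benzaldehyde is converted by Baeyer–Villiger oxidation (m-CPBA, CH2Cl2) into 2,3-bis(benzyloxy)phenyl formate F4 and by methanolysis (K2CO3, MeOH) into 2,3-bis(benzyloxy)phenol F5. F5 (3 equiv) and 15 under the conditions of step 13 should give 2,3-bis(benzyloxy)-4-{(2R,3R,4S)-3,7,8-tris(benzyloxy)-2-[4-(benzyloxy)phenyl]-3,4-dihydro-2H-chromen-4-yl}phenol F6 by attack para to the hydroxyl. Magnesium-mediated ortho-formylation (MgCl2, Et3N, paraformaldehyde, MeCN, reflux) at the only free ortho position then gives 16. An ortho-alkylated regioisomer has no free ortho position, is not formylated and is removed at that stage.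

Step 12. Most likely to go wrong: competing hydride abstraction at C2–H (benzylic to ring B and next to O1) and over-oxidation toward flavene or flavylium species, since ring A lacks the 5-oxygen that makes C4 oxidation easy in other series. Fallback, setting out from 9 and coming back at 15: the C4 oxygen is taken from the alkene. Dimethyldioxirane epoxidation of 9 anti to the aryl group gives the 3,4-epoxide of 9 F7, opened in the same flask at C4 by 2-ethoxyethanol (pyridinium p-toluenesulfonate, catalytic) to (2R,3S,4S)-7,8-bis(benzyloxy)-2-[4-(benzyloxy)phenyl]-4-(2-ethoxyethoxy)-3,4-dihydro-2H-chromen-3-ol F8. Dess–Martin oxidation gives (2R,4S)-7,8-bis(benzyloxy)-2-[4-(benzyloxy)phenyl]-4-(2-ethoxyethoxy)-2H-chromen-3(4H)-one F9, and LiBH(s-Bu)3 at −78 °C the 2,3-cis alcohol (2R,3R,4S)-7,8-bis(benzyloxy)-2-[4-(benzyloxy)phenyl]-4-(2-ethoxyethoxy)-3,4-dihydro-2H-chromen-3-ol F10. NaH and BnBr then give 15. F8 is drawn as the 4β ether expected from axial attack; the C4 epimer would serve equally, since step 13 ionises this centre.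

Step 15. Most likely to go wrong: slow turnover on the large aryloxide that is substituted at both ortho positions, so that the branched ether re-ionises and leaks to the linear cinnamyl ether or loses purity at C2', and interference of the ortho-vinyl group with the metal. Fallback, setting out from 16 and coming back at 18: the order of etherification and olefination is reversed. The lithium aryloxide of 16 and 6 under the conditions of step 15 should give 3,4-bis(benzyloxy)-2-{[(1S)-1-[4-(benzyloxy)phenyl]prop-2-en-1-yl]oxy}-5-Fl-benzaldehyde F11, and Wittig methylenation (Ph3PCH3Br, KOt-Bu, THF, 0 °C) of F11 gives 18.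

Step 17. Most likely to go wrong: rearrangement of the epoxide by hydride shift to the 3'-ketone, oxidation of the electron-rich rings by excess dioxirane, and base-induced ring opening or epimerisation of the dihydroflavonol. Fallback, setting out from 19 and coming back at 21: OsO4 (catalytic) with N-methylmorpholine N-oxide in acetone/water should add anti to the 2'-aryl group to give the 3',4'-cis diol (2R,3S,4S)-7,8-bis(benzyloxy)-2-[4-(benzyloxy)phenyl]-6-Fl-3,4-dihydro-2H-chromene-3,4-diol F12, whose benzylic 4'-hydroxyl is then oxidised selectively with MnO2 in CH2Cl2 to give 21.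

Step 19. Most likely to go wrong: hydrogenolysis of the benzylic C4'–OH or C2–O1 bonds along with the benzyl ethers, and acid-induced epimerisation at C4' during isolation. Fallback, setting out from 21 and coming back at 23: the order of the last two steps is reversed. Hydrogenolysis of 21 (H2, Pd(OH)2/C, THF/MeOH), where C4' is a carbonyl and not a benzylic alcohol, gives (2R,3R)-3,7,8-trihydroxy-2-(4-hydroxyphenyl)-6-[(2R,3R,4S)-3,7,8-trihydroxy-2-(4-hydroxyphenyl)-3,4-dihydro-2H-chromen-4-yl]-2,3-dihydro-4H-chromen-4-one F13, and NaBH4 in EtOH at 0 °C reduces F13 to 23.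

## Further compounds

F1 | step 16 | 2-[(E)-2-[4-(benzyloxy)phenyl]ethenyl]-1,3,2-benzodioxaborole | c1ccccc1COc1ccc(cc1)/C=C/B1Oc2ccccc2O1
F2 | step 16 | (E)-2-[4-(benzyloxy)phenyl]ethenylboronic acid | OB(O)/C=C/c1ccc(OCc2ccccc2)cc1
F3 | step 16 | C2' epimer of 19 (lower unit 2R) | c1ccccc1COc1ccc(cc1)[C@H]1Oc2c(ccc(OCc3ccccc3)c2OCc2ccccc2)[C@H](c2cc3c(c(OCc4ccccc4)c2OCc2ccccc2)O[C@@H](c2ccc(OCc4ccccc4)cc2)C=C3)[C@H]1OCc1ccccc1
F4 | step 13 | 2,3-bis(benzyloxy)phenyl formate | O=COc1cccc(OCc2ccccc2)c1OCc1ccccc1
F5 | step 13 | 2,3-bis(benzyloxy)phenol | Oc1cccc(OCc2ccccc2)c1OCc1ccccc1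
F6 | step 13 | 2,3-bis(benzyloxy)-4-{(2R,3R,4S)-3,7,8-tris(benzyloxy)-2-[4-(benzyloxy)phenyl]-3,4-dihydro-2H-chromen-4-yl}phenol | c1ccccc1COc1ccc(cc1)[C@H]1Oc2c(ccc(OCc3ccccc3)c2OCc2ccccc2)[C@H](c2ccc(O)c(OCc3ccccc3)c2OCc2ccccc2)[C@H]1OCc1ccccc1
F7 | step 12 | 3,4-epoxide of 9 on the face opposite the 2-aryl group | c1ccccc1COc1ccc(cc1)[C@H]1Oc2c(ccc(OCc3ccccc3)c2OCc2ccccc2)[C@@H]2O[C@H]12
F8 | step 12 | (2R,3S,4S)-7,8-bis(benzyloxy)-2-[4-(benzyloxy)phenyl]-4-(2-ethoxyethoxy)-3,4-dihydro-2H-chromen-3-ol | c1ccccc1COc1ccc(cc1)[C@H]1Oc2c(ccc(OCc3ccccc3)c2OCc2ccccc2)[C@H](OCCOCC)[C@@H]1O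
F9 | step 12 | (2R,4S)-7,8-bis(benzyloxy)-2-[4-(benzyloxy)phenyl]-4-(2-ethoxyethoxy)-2H-chromen-3(4H)-one | c1ccccc1COc1ccc(cc1)[C@H]1Oc2c(ccc(OCc3ccccc3)c2OCc2ccccc2)[C@H](OCCOCC)C1=O
F10 | step 12 | (2R,3R,4S)-7,8-bis(benzyloxy)-2-[4-(benzyloxy)phenyl]-4-(2-ethoxyethoxy)-3,4-dihydro-2H-chromen-3-ol | c1ccccc1COc1ccc(cc1)[C@H]1Oc2c(ccc(OCc3ccccc3)c2OCc2ccccc2)[C@H](OCCOCC)[C@H]1O
F11 | step 15 | 3,4-bis(benzyloxy)-2-{[(1S)-1-[4-(benzyloxy)phenyl]prop-2-en-1-yl]oxy}-5-{(2R,3R,4R)-3,7,8-tris(benzyloxy)-2-[4-(benzyloxy)phenyl]-3,4-dihydro-2H-chromen-4-yl}benzaldehyde | c1ccccc1COc1ccc(cc1)[C@H]1Oc2c(ccc(OCc3ccccc3)c2OCc2ccccc2)[C@H](c2cc(C=O)c(O[C@@H](C=C)c3ccc(OCc4ccccc4)cc3)c(OCc3ccccc3)c2OCc2ccccc2)[C@H]1OCc1ccccc1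
F12 | step 17 | (2R,3S,4S)-7,8-bis(benzyloxy)-2-[4-(benzyloxy)phenyl]-6-{(2R,3R,4R)-3,7,8-tris(benzyloxy)-2-[4-(benzyloxy)phenyl]-3,4-dihydro-2H-chromen-4-yl}-3,4-dihydro-2H-chromene-3,4-diol (3',4'-cis) | c1ccccc1COc1ccc(cc1)[C@H]1Oc2c(ccc(OCc3ccccc3)c2OCc2ccccc2)[C@H](c2cc3c(c(OCc4ccccc4)c2OCc2ccccc2)O[C@H](c2ccc(OCc4ccccc4)cc2)[C@@H](O)[C@H]3O)[C@H]1OCc1ccccc1
F13 | step 19 | (2R,3R)-3,7,8-trihydroxy-2-(4-hydroxyphenyl)-6-[(2R,3R,4S)-3,7,8-trihydroxy-2-(4-hydroxyphenyl)-3,4-dihydro-2H-chromen-4-yl]-2,3-dihydro-4H-chromen-4-one | Oc1ccc(cc1)[C@H]1Oc2c(ccc(O)c2O)[C@H](c2cc3c(c(O)c2O)O[C@H](c2ccc(O)cc2)[C@@H](O)C3=O)[C@H]1O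
A1 | alternative 1 | open-chain 3-[4-(benzyloxy)phenyl]-3-[2,3-bis(benzyloxy)phenoxy]propane-1,2-diyl dibenzoate carrying at C1 the 6-position of (2R,3R)-3,7,8-tris(benzyloxy)-2-[4-(benzyloxy)phenyl]chroman-4-one, either C1 epimer | c1ccccc1COc1ccc(cc1)[C@@H](Oc1cccc(OCc2ccccc2)c1OCc1ccccc1)[C@H](OC(=O)c1ccccc1)C(OC(=O)c1ccccc1)c1cc2c(c(OCc3ccccc3)c1OCc1ccccc1)O[C@H](c1ccc(OCc3ccccc3)cc1)[C@@H](OCc1ccccc1)C2=O
A2 | alternative 1 | benzyl-protected dimer with upper 3-O-benzoate and lower 3'-O-benzyl-4'-ketone | c1ccccc1COc1ccc(cc1)[C@H]1Oc2c(ccc(OCc3ccccc3)c2OCc2ccccc2)[C@H](c2cc3c(c(OCc4ccccc4)c2OCc2ccccc2)O[C@H](c2ccc(OCc4ccccc4)cc2)[C@@H](OCc2ccccc2)C3=O)[C@H]1OC(=O)c1ccccc1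
A3 | alternative 2 | open-chain anti 1-[4-(benzyloxy)phenyl]-2-(benzyloxy)-3-[3,4-bis(benzyloxy)-2-hydroxyphenyl]propan-1-ol carrying at C3 the 6-position of the lower 3',4'-bis(tert-butyldimethylsilyl) ether of the benzylated flavan-3,4-diol | c1ccccc1COc1ccc(cc1)[C@H](O)[C@H](OCc1ccccc1)[C@H](c1ccc(OCc2ccccc2)c(OCc2ccccc2)c1O)c1cc2c(c(OCc3ccccc3)c1OCc1ccccc1)O[C@H](c1ccc(OCc3ccccc3)cc1)[C@@H](O[Si](C)(C)C(C)(C)C)[C@@H]2O[Si](C)(C)C(C)(C)C
A4 | alternative 2 | fully protected dimer, benzyl ethers and lower 3',4'-bis(tert-butyldimethylsilyl) ether | c1ccccc1COc1ccc(cc1)[C@H]1Oc2c(ccc(OCc3ccccc3)c2OCc2ccccc2)[C@H](c2cc3c(c(OCc4ccccc4)c2OCc2ccccc2)O[C@H](c2ccc(OCc4ccccc4)cc2)[C@@H](O[Si](C)(C)C(C)(C)C)[C@@H]3O[Si](C)(C)C(C)(C)C)[C@H]1OCc1ccccc1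
A5 | alternative 3 | 2-(benzyloxy)-1-methoxy-1,3-bis(trimethylsilyloxy)buta-1,3-diene carrying at C4 the upper tetra-O-benzyl flavan-4-yl group | COC(O[Si](C)(C)C)=C(OCc1ccccc1)C(O[Si](C)(C)C)=C[C@H]1c2ccc(OCc3ccccc3)c(OCc3ccccc3)c2O[C@H](c2ccc(OCc3ccccc3)cc2)[C@@H]1OCc1ccccc1
A6 | alternative 3 | 3-butyn-2-one | CC(=O)C#C
A7 | alternative 3 | 3-benzyloxy-2,4-dihydroxy-5-(upper tetra-O-benzyl flavan-4-yl)acetophenone | c1ccccc1COc1ccc(cc1)[C@H]1Oc2c(ccc(OCc3ccccc3)c2OCc2ccccc2)[C@H](c2cc(C(C)=O)c(O)c(OCc3ccccc3)c2O)[C@H]1OCc1ccccc1
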